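The numbers in the tables were computed for an exercise; noise was put on by code.

Slowness is the thing to measure in these runs, so for the quick number you asked for I take a single measure of it.

| flask | solid substrate | reagent | remark | time |
|---|---|---|---|---|
| theta | 12 mM | 30 mM | run made earlier |  |
| alpha | 19 mM | 30 mM | run made earlier |  |
| beta | 25 mM | 60 mM | run made earlier |  |
| flask | 25 mM | 30.0 mM |  | 10 d |

| run | time / d | target / % |
|---|---|---|
| theta | 1.04 | 0.9 |
| theta | 3.00 | 16.2 |
| theta | 6.00 | 60.2 |
| theta | 8.00 | 76.7 |
| theta | 12.0 | 93.9 |
| alpha | 2.50 | 6.2 |
| alpha | 5.00 | 31.7 |
| alpha | 8.00 | 66.2 |
| alpha | 10.0 | 78.8 |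
| alpha | 12.0 | 86.0 |
| beta | 1.04 | 1.6 |
| beta | 3.00 | 11.4 |
| beta | 6.00 | 44.2 |
| beta | 8.00 | 70.2 |
| beta | 12.0 | 93.7 |

(standard deviation of a reading: 0.5 percentage points)

- given per volume of solution although it is solid: solid substrate
- what was read earlier has a scatter of 0.5 percentage points, one standard deviation
- at the start none of the solid substrate is in solution

1. the target standing at 10 d, as a percentage of the solid substrate charged
2. the change that raises the amount of target at 10 d, in percent of the solid substrate charged most ("none" if none brings more than 2 percentage points) (red / ochre / violet / none)
3. amount of target at 10 d, in percent of the solid substrate charged, after red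

- red: doubling the amount of reagent, all else as stated
- ochre: doubling the dissolution coefficient of the solid substrate, all else as stated
- violet: doubling the solubility of the solid substrate, all else as stated

Take the half-time, the moment at which target stands at half of the solid substrate charged, read by straight lines between neighbouring readings. At the same reagent, the theta run reaches it at 5.30 d and the alpha run, with its larger charge, at 6.59 d. Dividing the logarithm of the ratio of half-times by the logarithm of the ratio of charges gives 0.473, the stretch exponent, the power of the charge that the half-time follows at fixed reagent.

Carried from the alpha run to your flask's 25 mM, it gives a half-time of 7.50 d. If the curves differ only by this stretch of time, which is my assumption, 10 d in your flask counts as 8.78 d in the alpha run, where its readings give me 71.1%. Your forecast says 65%, which is lower than my figure. It also names red with 85.5%, reasoning that “Red is exactly the beta run”.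

    starting material → intermediate A (k = 0.0281 h⁻¹)
    reagent + intermediate A ⇌ intermediate B (K = 69.0 M⁻¹, k = 1.74 M⁻¹ h⁻¹)
    intermediate B → target (k = 0.0304 h⁻¹)
    solid substrate ⇌ starting material, rate k4*(cs4 - [starting material]) while solid is left; crystals form when [starting material] > cs4 (solubility = 14.0 mM, k = 0.0179 h⁻¹)

The flask gives 69.7%, and 85.3% after red, whose gain of 16 percentage points is more than violet's 9.4 points or ochre's 7.4 points. Now take the neighbour charged with 100 mM of solid substrate. That neighbour has no half-time to reach, since half of its charge, 50.0 mM, is more than the 30.0 mM of reagent charged, and the scheme spends one reagent for each target. So the stretch exponent serves there as a stretch of time, and an extrapolated one: the 10 d of that neighbour counts as 4.56 d in the alpha run, whose readings give 27.2%. That neighbour holds 18.8% target, with 61.1% of its charge still standing as solid substrate.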